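## The problem

The target, 2,2',5,5',6,6'-hexabromo-1H,1'H-3,3'-biindole (13), consists of two identical NH-indoles joined through C3 and C3'. It has no stereocentre, and the biaryl axis, flanked only by the C2 bromines and the peri hydrogens at C4 and C4', carries no descriptor, so nothing has to be controlled or relayed in three dimensions. The real difficulty is positional: each benzo ring must carry adjacent bromines at C5 and C6, and since bromination of a finished biindole cannot be trusted to pick exactly those two of four benzenoid positions, the pattern has to arrive with the arene. The C3–C3' bond links the two most nucleophilic carbons of two indoles, and oxidative dimerisation of indoles is prone to mixed 2,3'-linkage and over-oxidation, so this bond is best in place before either heterocycle exists. The C2–Br bonds are the fragile part, because a 2-bromo-NH-indole tolerates neither hot acid nor zerovalent metals nor hydride, and these two bromines should therefore go in last; the aryl C–Br bonds in turn rule out hydrogenolysis, dissolving metals and late cross-coupling. The enabling feature is that C2, C3, C3' and C2' form an unbranched four-carbon chain whose terminal carbons each bear an N-aryl nitrogen. That chain is the C2–C5 segment of a 2,5-dioxoadipate and each N-aryl unit is half of an arylhydrazine, so both pyrrole rings can be closed by Fischer indolisation around a central bond that already exists.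

## Retrosynthesis

**C2–Br and C2'–Br (13 ⇒ 12).** The two pyrrole bromines are removed first, leading to 5,5',6,6'-tetrabromo-1H,1'H-3,3'-biindole (12). These are the only bromines an electrophile can place with confidence: in a 3-substituted indole C2 is the one reactive pyrrole position, and the benzo rings are deactivated by two bromines each. Installing them earlier is excluded, since the Fischer closure used here cannot deliver a 2-bromoindole and the bond would not survive the acid and copper steps. The forward reaction needs two equivalents of a mild Br+ source at low temperature.

**C2–H back to C2–CO2Et (12 ⇒ 11 ⇒ 10).** A carboxyl group is added to each C2, giving diacid 11 and then diethyl 5,5',6,6'-tetrabromo-1H,1'H-3,3'-biindole-2,2'-dicarboxylate (10). This turns the C2–C3–C3'–C2' chain into a bis(α-keto ester). The esters make the hydrazones available by azo coupling, keep them stable, leave only one direction of enolisation, and temper the electron-rich biindole in hot acid. A 2-unsubstituted variant (a succinaldehyde bis-hydrazone) would instead cyclise to N-amino heterocycles. The price is saponification and protodecarboxylation, both routine for indole-2-carboxylates.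

**C3–C3a and N1–C2 in both halves (10 ⇒ 8, the key cut).** Both pyrrole rings are opened at once, giving diethyl (2Z,5Z)-2,5-bis[2-(3,4-dibromophenyl)hydrazinylidene]hexanedioate (8). Cutting C3–C3' instead would require an oxidative or metal-mediated coupling of two hindered, brominated indoles. The Fischer cut leaves that bond untouched and removes two rings and four skeletal bonds in one operation, down to an acyclic, symmetric C6 chain. The forward reaction demands two [3,3] shifts that both go to the ortho carbon remote from bromine. The second closure runs through mono-indole 9.

**The two N–N=C units (8 ⇒ 4 + 6).** Each hydrazone is traced to an azo coupling between 3,4-dibromobenzenediazonium chloride (6, from 3,4-dibromoaniline 5) and an activated adipate α-carbon. Direct condensation would need diethyl 2,5-dioxoadipate, which is not a stock chemical, and a separately prepared arylhydrazine. The Japp–Klingemann route uses diethyl 2,3-dioxocyclohexane-1,4-dicarboxylate (4), where an oxalyl bridge activates both α-carbons and is then expelled as oxalic acid. The forward step must couple twice and cleave the acyl C–C bond twice, passing through ring-opened monohydrazone 7, without touching the esters.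

**The oxalyl bridge (4 ⇒ 1 + 2).** The two C–C bonds between the adipate α-carbons and the bridge are cut, giving diethyl adipate (1) and diethyl oxalate (2). This is a crossed Claisen condensation followed by a ring-closing one through acyclic adduct 3. Both esters are bulk chemicals, and because oxalate cannot enolise and is the stronger electrophile, the cross-condensation has only one sense and should outrun Dieckmann closure of adipate on itself.

## Roads not taken

Alternative 1: Aryne annulation. The cut is N1–C7a and C3–C3a in both halves, leaving the chain N–CH2–C(=O)–C(=O)–CH2–N in the form of N,N'-(2,3-dioxobutane-1,4-diyl)bis(4-methylbenzenesulfonamide) A2. CsF releases the aryne from 4,5-dibromo-2-(trimethylsilyl)phenyl trifluoromethanesulfonate A1. Each sulfonamide nitrogen of A2 adds to it and the resulting aryl anion adds to the neighbouring ketone, giving the bis(3-hydroxyindoline) A3, drawn as the (3R,3'S) meso form.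
- Merits: the aryne is symmetric about its reacting bond, so the 5,6-dibromo pattern cannot come out wrong. In this respect it is better than the chosen plan, whose [3,3] shift has two ortho carbons to choose from. The C3–C3' bond is also preformed.
- Weak points: A1 needs several steps, including placing a silyl group next to a triflate on a ring that already carries two bromines. A2 is a 1,2-dione with acidic N–H and α-CH2 groups, prone to enolisation and aldol or benzilic-type decay under basic fluoride. Proton transfer to the aryl anion would give plain N-arylation. The second annulation adds to a ketone beside a fully substituted alkoxide.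
- After the key step: A3 still needs double dehydration of a bis-tertiary 1,2-diol, where pinacol rearrangement is the natural acid pathway. Two tosyl groups must then be removed without reducing C–Br, followed by C2 bromination.
- Comparison: well over ten steps against six. The chosen plan answers the regiochemical certainty of this road with the steric bias of the flanked ortho carbon, isomer separation at the crystalline diester stage, and a regiodefined fallback.

Alternative 2: Aminopalladation–dimerisation. The cut is both N1–C2 bonds and C3–C3'. Two molecules of 4,5-dibromo-2-[(trimethylsilyl)ethynyl]aniline A4 are cyclised and coupled with PdCl2 (divalent palladium), CuCl2 (divalent copper) and O2. The product is 5,5',6,6'-tetrabromo-2,2'-bis(trimethylsilyl)-1H,1'H-3,3'-biindole A5.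
- Merits: the regiochemistry of A4 is fixed by electrophilic iodination of 5 at its open ortho position. The silyl groups of A5 can be exchanged for bromine by ipso-bromodesilylation. The sequence is about four operations from 5, which is shorter than the chosen route and regiochemically safer.
- Weak points: the catalytic cycle passes through zerovalent palladium before reoxidation, in the presence of electron-poor aryl bromides in substrate and product, so oxidative addition and oligomerisation are a risk. The dibromoaniline nitrogen of A4 is a weak nucleophile for aminopalladation. Protodepalladation would give a monomeric 2-silylindole. Chloride and copper can strip the alkynyl silane and open Glaser coupling. The new bond must form between two carbons each flanked by a trimethylsilyl group.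
- Comparison: the chosen plan offers a ring-forming step free of transition metals, a C3–C3' bond that never has to be made by coupling, and classical chemistry at every stage. Because this alternative is short and regiodefined, it is kept as the fallback for the key step.

Alternative 3: Double Bergman cycloaromatisation. The cut is C5–C6 and C5'–C6', that is, both benzene rings. The precursor is dimethyl 4,4',5,5'-tetrakis(bromoethynyl)-1H,1'H-3,3'-bipyrrole-2,2'-dicarboxylate A6. Heating A6 with 1,4-cyclohexadiene should give dimethyl 5,5',6,6'-tetrabromo-1H,1'H-3,3'-biindole-2,2'-dicarboxylate A7. Diester A7 is the methyl analogue of 10.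
- Merits: each bromine is carried on an alkyne terminus, so the 5,6-pattern of A7 is fixed by construction with no regiochemical question.
- Weak points: an enediyne fused to a five-membered ring has widely separated alkyne termini and needs high temperature to cyclise. The 1,4-diradical sits next to C–Br bonds, and the hydrogen donor can also reduce bromoalkynes and aryl bromides. A6 needs a fully substituted bipyrrole, fourfold alkynylation and fourfold alkyne bromination, and is unlikely to be stable.
- Comparison: A7 would join the main route at the saponification stage, so this road reaches the same kind of diester as step 3 at several times the step count and with a far more fragile precursor. It is better than the chosen plan only in regiochemical certainty.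

Key step: step 3

Remarks on the chemistry:
- Compounds 3, 4 and 7 are drawn as keto tautomers but exist largely as enols, so their sp3 α-carbons have no defined configuration.
- Hydrazones 7, 8 and 9 are drawn as the hydrogen-bonded Z isomers; any E isomer equilibrates in the acid of step 3.
- The biaryl axis of 10–13 is treated as not configurationally stable, in line with the target structure.

Step 1
Reactants: 1 diethyl adipate; 2 diethyl oxalate
Product: 4 diethyl 2,3-dioxocyclohexane-1,4-dicarboxylate, via triethyl 1-oxopentane-1,2,5-tricarboxylate 3 (not isolated)
Conditions: NaOEt (2.2 equiv), EtOH/Et2O, 0 °C → reflux; then aq. HCl, 0 °C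
Reagents that add atoms: none
Why: Crossed Claisen condensation of the adipate enolate with non-enolisable diethyl oxalate gives 3, and a second, ring-closing Claisen (Dieckmann-type) attack of the other α-carbon on the remaining oxalate ester forms the six-membered ring. Formation of the doubly stabilised bis-enolate drives the sequence, and the product should be isolated as its enol after acidification.

Step 2
Reactants: 5 3,4-dibromoaniline; 4 diethyl 2,3-dioxocyclohexane-1,4-dicarboxylate
Product: 8 diethyl (2Z,5Z)-2,5-bis[2-(3,4-dibromophenyl)hydrazinylidene]hexanedioate, via 3,4-dibromobenzenediazonium chloride 6 (not isolated), via ring-opened monohydrazone 7 (not isolated)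
Conditions: 5 (2.1 equiv), NaNO2, aq. HCl, 0 °C; then 4, NaOAc, EtOH/H2O, 0 °C → rt
Reagents that add atoms: sodium nitrite, [Na+].[O-]N=O
Why: Double Japp–Klingemann reaction: azo coupling at an enolised β-keto ester carbon gives an azo ester that cannot tautomerise, so water attacks the adjacent, highly electrophilic 1,2-dione carbonyl and the C–C bond breaks, opening the ring to hydrazone 7. The same coupling and acyl cleavage at the second α-carbon expels oxalic acid and should leave the sparingly soluble bis-hydrazone 8, with both esters intact at the buffered pH.

Step 3
Reactants: 8 diethyl (2Z,5Z)-2,5-bis[2-(3,4-dibromophenyl)hydrazinylidene]hexanedioate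
Product: 10 diethyl 5,5',6,6'-tetrabromo-1H,1'H-3,3'-biindole-2,2'-dicarboxylate, via mono-indole hydrazone 9 (not isolated)
Conditions: polyphosphoric acid, toluene, 100–110 °C; then ice/H2O; crystallisation
Reagents that add atoms: none
Why: This is a Fischer indole synthesis run twice on one chain. Acid tautomerises each hydrazone to its ene-hydrazine, which can only form toward the central CH2 because the other substituent on the C=N carbon is the ester. A [3,3]-sigmatropic (diaza-Cope) shift then breaks N–N and joins the former CH2 carbon to an ortho carbon of the dibromoaryl ring (C3–C3a), and rearomatisation frees the aniline nitrogen. That nitrogen adds to the protonated imine carbon in a 5-exo-trig closure (N1–C2) and the aminal loses ammonia to give 9, whose remaining hydrazone enolises toward the indol-3-yl CH2 (a conjugated ene-hydrazine) and closes the second pyrrole ring by the same events and the same 5-exo-trig mode. The closest known reaction is the acid cyclisation of Japp–Klingemann-derived α-keto ester arylhydrazones to indole-2-carboxylates, halogenated examples included. No stereocentre is formed. The selectivity needed is regiochemical: each shift must use the ortho carbon para to bromine rather than the one wedged between nitrogen and bromine, and this should be favoured by the flanking bromine (buttressed by its neighbour) and by the peri clash it would have with the C3 substituent, a CH2 group in the first closure and a 2-carbethoxyindol-3-yl group in the second; the symmetric 5,6/5',6' isomer should be separable from any 4,5-containing isomer by crystallisation. Diversion to N-amino heterocycles is disfavoured because no free ketone is present and the hydrazone N–H is deactivated by the dibromoaryl ring and the conjugated ester.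

Step 4
Reactants: 10 diethyl 5,5',6,6'-tetrabromo-1H,1'H-3,3'-biindole-2,2'-dicarboxylate
Product: 11 5,5',6,6'-tetrabromo-1H,1'H-3,3'-biindole-2,2'-dicarboxylic acid
Conditions: NaOH, EtOH/THF/H2O, reflux; then aq. HCl
Reagents that add atoms: sodium hydroxide, [Na+].[OH-]
Why: Saponification of the two indole-2-carboxylate esters by acyl–oxygen cleavage; aryl bromides are inert to aqueous hydroxide and the diacid should precipitate on acidification.

Step 5
Reactants: 11 5,5',6,6'-tetrabromo-1H,1'H-3,3'-biindole-2,2'-dicarboxylic acid
Product: 12 5,5',6,6'-tetrabromo-1H,1'H-3,3'-biindole
Conditions: Cu2O (0.2 equiv), 1,10-phenanthroline (0.4 equiv), quinoline/NMP, 170 °C, Ar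
Reagents that add atoms: none
Why: Copper-mediated protodecarboxylation of indole-2-carboxylic acids, the classical close of the Fischer/indole-2-carboxylate sequence, which is routinely applied to bromoindole-2-carboxylic acids. The phenanthroline ligand allows a temperature low enough to spare the aryl C–Br bonds.

Step 6
Reactants: 12 5,5',6,6'-tetrabromo-1H,1'H-3,3'-biindole
Product: 13 2,2',5,5',6,6'-hexabromo-1H,1'H-3,3'-biindole
Conditions: NBS (2.05 equiv), THF, −78 → 0 °C, dark
Reagents that add atoms: N-bromosuccinimide, O=C1CCC(=O)N1Br
Why: Electrophilic bromination of a 3-substituted indole at C2 (attack at C3, 1,2-shift of bromine, loss of the C2 proton). The dibrominated benzo rings are deactivated, so C2 and C2' are the only reactive positions and two equivalents should stop at the hexabromide.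

## Compound list

1 | diethyl adipate | CCOC(=O)CCCCC(=O)OCC | starting material
2 | diethyl oxalate | CCOC(=O)C(=O)OCC | starting material
3 | triethyl 1-oxopentane-1,2,5-tricarboxylate (racemic, enolisable) | CCOC(=O)C(=O)C(C(=O)OCC)CCCC(=O)OCC | intermediate
4 | diethyl 2,3-dioxocyclohexane-1,4-dicarboxylate (enolised; C1/C4 not defined) | CCOC(=O)C1CCC(C(=O)OCC)C(=O)C1=O | intermediate
5 | 3,4-dibromoaniline | Nc1ccc(Br)c(Br)c1 | starting material
6 | 3,4-dibromobenzenediazonium chloride | N#[N+]c1ccc(Br)c(Br)c1.[Cl-] | intermediate
7 | (6Z)-6-[2-(3,4-dibromophenyl)hydrazinylidene]-7-ethoxy-3-(ethoxycarbonyl)-2,7-dioxoheptanoic acid (C3 not defined) | OC(=O)C(=O)C(C(=O)OCC)CC/C(=N/Nc1ccc(Br)c(Br)c1)C(=O)OCC | intermediate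
8 | diethyl (2Z,5Z)-2,5-bis[2-(3,4-dibromophenyl)hydrazinylidene]hexanedioate | CCOC(=O)/C(=N\Nc1ccc(Br)c(Br)c1)CC/C(=N/Nc1ccc(Br)c(Br)c1)C(=O)OCC | intermediate
9 | ethyl 5,6-dibromo-3-{(2Z)-2-[2-(3,4-dibromophenyl)hydrazinylidene]-3-ethoxy-3-oxopropyl}-1H-indole-2-carboxylate | CCOC(=O)c1[nH]c2cc(Br)c(Br)cc2c1C/C(=N/Nc1ccc(Br)c(Br)c1)C(=O)OCC | intermediate
10 | diethyl 5,5',6,6'-tetrabromo-1H,1'H-3,3'-biindole-2,2'-dicarboxylate | CCOC(=O)c1[nH]c2cc(Br)c(Br)cc2c1-c1c(C(=O)OCC)[nH]c2cc(Br)c(Br)cc12 | intermediate
11 | 5,5',6,6'-tetrabromo-1H,1'H-3,3'-biindole-2,2'-dicarboxylic acid | OC(=O)c1[nH]c2cc(Br)c(Br)cc2c1-c1c(C(=O)O)[nH]c2cc(Br)c(Br)cc12 | intermediate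
12 | 5,5',6,6'-tetrabromo-1H,1'H-3,3'-biindole | Brc1cc2[nH]cc(-c3c[nH]c4cc(Br)c(Br)cc34)c2cc1Br | intermediate
13 | 2,2',5,5',6,6'-hexabromo-1H,1'H-3,3'-biindole | Brc1cc2[nH]c(Br)c(-c3c(Br)[nH]c4cc(Br)c(Br)cc34)c2cc1Br | target

## Step count and risks

Total: 6 steps. Longest linear sequence: 6 steps (1 and 2 to 13); 3,4-dibromoaniline 5 enters at step 2.

**Step 3 (key step).** The most likely failure is loss of regiocontrol in one or both [3,3] shifts, with bond formation at the bromine-flanked ortho carbon, which would spread the material over three isomeric biindoles. Second to that is stalling after the first closure on the deactivated ring, or cyclisation of a hydrazone N–H onto the second hydrazone carbon to give a six-membered N-aryl heterocycle. The fallback fixes the regiochemistry by electrophilic substitution, which avoids the carbon between NH2 and Br far more strictly than a sigmatropic shift; it sets out from 5 and comes back at 12.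
- 5 is iodinated with ICl in AcOH at its open ortho position to give 4,5-dibromo-2-iodoaniline F1.
- Sonogashira coupling with ethynyltrimethylsilane (PdCl2(PPh3)2, CuI, Et3N, rt; C–I reacts before C–Br) gives 4,5-dibromo-2-[(trimethylsilyl)ethynyl]aniline F2 (the compound called A4 above).
- Aminopalladation–homocoupling with PdCl2, CuCl2 and O2 gives 5,5',6,6'-tetrabromo-2,2'-bis(trimethylsilyl)-1H,1'H-3,3'-biindole F3 (the compound called A5 above).
- TBAF in THF removes both silyl groups to give 12, which re-enters at step 6.

**Step 2.** The risks are incomplete second coupling or cleavage, over-coupling of the product hydrazone with excess diazonium salt to a formazan, and ester hydrolysis that would switch the cleavage to decarboxylation with the ring retained. The fallback replaces acyl cleavage by loss of CO2; it sets out from diazonium salt 6 and comes back at 8.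
- Diethyl malonate is alkylated at both ends of 1,2-dibromoethane (NaOEt, EtOH, excess sodiomalonate to outrun intramolecular ring closure of the mono-alkylated stage) to give tetraethyl butane-1,1,4,4-tetracarboxylate F4.
- One ester of each malonate unit is saponified (KOH, 2 equiv, EtOH, rt) to give 2,5-bis(ethoxycarbonyl)hexanedioic acid F5.
- Its dipotassium salt is coupled with 6 at 0 °C; each azo acid loses CO2 (decarboxylative Japp–Klingemann variant) to give 8.

**Step 5.** Copper may insert into aryl C–Br bonds at high temperature, causing reductive debromination or Ullmann-type coupling. Decarboxylation may also stop halfway, or an intramolecular anhydride may form between the two neighbouring carboxyl groups. The fallback avoids the metal and protodecarboxylation entirely; it sets out from 11 and comes back at 13. Diacid 11 is treated with NBS (2.1 equiv) in DMF at 0 °C → rt, so that each carboxyl is replaced directly by bromine through ipso-bromodecarboxylation (halodecarboxylation of an electron-rich heteroaromatic acid: bromonium attack on the pyrrole ring, ipso substitution at C2 and loss of CO2 in place of a proton). No new compound is made, and 12 and step 6 are bypassed.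

**Step 6.** Possible failures are over-bromination at a benzenoid carbon or on nitrogen, hydrolysis of the 3-bromoindolenine intermediate to an oxindole, and incomplete second bromination because of poor solubility. The fallback moves from electrophilic to anionic C2 functionalisation; it sets out from 12 and comes back at 13.
- 12 is protected with Boc2O/DMAP to give di-tert-butyl 5,5',6,6'-tetrabromo-1H,1'H-3,3'-biindole-1,1'-dicarboxylate F6.
- Carbamate-directed lithiation at C2 and C2' (LiN(iPr)2, THF, −78 °C) and quench with 1,2-dibromotetrachloroethane gives di-tert-butyl 2,2',5,5',6,6'-hexabromo-1H,1'H-3,3'-biindole-1,1'-dicarboxylate F7.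
- Thermolysis of the carbamates (neat or in diphenyl ether, about 180 °C) gives 13.

## Further compounds

F1 | step 3 | 4,5-dibromo-2-iodoaniline | Nc1cc(Br)c(Br)cc1I
F2 | step 3 | 4,5-dibromo-2-[(trimethylsilyl)ethynyl]aniline | C[Si](C)(C)C#Cc1cc(Br)c(Br)cc1N
F3 | step 3 | 5,5',6,6'-tetrabromo-2,2'-bis(trimethylsilyl)-1H,1'H-3,3'-biindole | C[Si](C)(C)c1[nH]c2cc(Br)c(Br)cc2c1-c1c([Si](C)(C)C)[nH]c2cc(Br)c(Br)cc12
F4 | step 2 | tetraethyl butane-1,1,4,4-tetracarboxylate | CCOC(=O)C(C(=O)OCC)CCC(C(=O)OCC)C(=O)OCC
F5 | step 2 | 2,5-bis(ethoxycarbonyl)hexanedioic acid (mixture of diastereomers) | CCOC(=O)C(C(=O)O)CCC(C(=O)O)C(=O)OCC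
F0 | step 5 | none | none
F6 | step 6 | di-tert-butyl 5,5',6,6'-tetrabromo-1H,1'H-3,3'-biindole-1,1'-dicarboxylate | CC(C)(C)OC(=O)n1cc(-c2cn(C(=O)OC(C)(C)C)c3cc(Br)c(Br)cc23)c2cc(Br)c(Br)cc21
F7 | step 6 | di-tert-butyl 2,2',5,5',6,6'-hexabromo-1H,1'H-3,3'-biindole-1,1'-dicarboxylate | CC(C)(C)OC(=O)n1c(Br)c(-c2c(Br)n(C(=O)OC(C)(C)C)c3cc(Br)c(Br)cc23)c2cc(Br)c(Br)cc21
A1 | alternative 1 | 4,5-dibromo-2-(trimethylsilyl)phenyl trifluoromethanesulfonate | C[Si](C)(C)c1cc(Br)c(Br)cc1OS(=O)(=O)C(F)(F)F
A2 | alternative 1 | N,N'-(2,3-dioxobutane-1,4-diyl)bis(4-methylbenzenesulfonamide) | Cc1ccc(cc1)S(=O)(=O)NCC(=O)C(=O)CNS(=O)(=O)c1ccc(C)cc1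
A3 | alternative 1 | (3R,3'S)-5,5',6,6'-tetrabromo-1,1'-bis(4-methylbenzenesulfonyl)-2,2',3,3'-tetrahydro-1H,1'H-3,3'-biindole-3,3'-diol | Cc1ccc(cc1)S(=O)(=O)N1C[C@](O)(c2cc(Br)c(Br)cc21)[C@@]1(O)CN(S(=O)(=O)c2ccc(C)cc2)c2cc(Br)c(Br)cc21
A4 | alternative 2 | 4,5-dibromo-2-[(trimethylsilyl)ethynyl]aniline | C[Si](C)(C)C#Cc1cc(Br)c(Br)cc1N
A5 | alternative 2 | 5,5',6,6'-tetrabromo-2,2'-bis(trimethylsilyl)-1H,1'H-3,3'-biindole | C[Si](C)(C)c1[nH]c2cc(Br)c(Br)cc2c1-c1c([Si](C)(C)C)[nH]c2cc(Br)c(Br)cc12
A6 | alternative 3 | dimethyl 4,4',5,5'-tetrakis(bromoethynyl)-1H,1'H-3,3'-bipyrrole-2,2'-dicarboxylate | COC(=O)c1[nH]c(C#CBr)c(C#CBr)c1-c1c(C(=O)OC)[nH]c(C#CBr)c1C#CBr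
A7 | alternative 3 | dimethyl 5,5',6,6'-tetrabromo-1H,1'H-3,3'-biindole-2,2'-dicarboxylate | COC(=O)c1[nH]c2cc(Br)c(Br)cc2c1-c1c(C(=O)OC)[nH]c2cc(Br)c(Br)cc12
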